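**Plan**

- The retrosynthesis cuts the two bonds from the bridging CH2 carbon, one to C1 of ring A (the 2,3-dibromo-4,5-dihydroxyphenyl ring) and one to C1 of ring B (the 3-bromo-2,4,6-trihydroxyphenyl ring).
- That single carbon is the only link between the rings, and both junction carbons are crowded (C1 of ring A next to the C2 bromine, C1 of ring B between two oxygen-bearing carbons). It is therefore introduced as carbon monoxide, bonded to both rings in one operation.
- Backward: the five O-methyl groups, the ring B bromine and the CH2 oxidation level are adjusted first; the resulting diaryl ketone falls apart into an aryl iodide, CO and an arylboronic acid.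
- Forward: ring A is elaborated from 5-bromovanillin (bromination, methylation, oxidation, iododecarboxylation) and joined to ring B through CO. The ketone is then reduced, ring B is brominated once, and all ethers are cleaved.
- No ring is built (both benzene rings are purchased) and the target has no stereocentre, so no stereochemistry has to be set.

Key step: step 5

Remark: all five phenols are carried as methyl ethers and released together in the last step; the racemic carbinol that appears in step 6 is reduced further in the same flask.

**Route**

Step 1
Reactants: 1 5-bromovanillin (3-bromo-4-hydroxy-5-methoxybenzaldehyde)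
Product: 2 2,3-dibromo-4-hydroxy-5-methoxybenzaldehyde (5,6-dibromovanillin)
Conditions: Br2 (1.2 equiv), Fe powder (cat.), AcOH, 25 to 60 °C
Reagents that add atoms: bromine, BrBr
Why: Electrophilic aromatic bromination with FeBr3 formed in the flask; of the two free positions, the one para to the methoxy group (C6 of the vanillin numbering) is the more activated, which is the well-precedented course to 5,6-dibromovanillin.

Step 2
Reactants: 2 2,3-dibromo-4-hydroxy-5-methoxybenzaldehyde
Product: 3 2,3-dibromo-4,5-dimethoxybenzaldehyde
Conditions: MeI, K2CO3, DMF, 25 to 50 °C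
Reagents that add atoms: iodomethane, CI
Why: Williamson ether synthesis; the acidic phenol flanked by bromine and methoxy is deprotonated by K2CO3 and the phenoxide is methylated by SN2, while the aldehyde and the aryl bromides are inert.

Step 3
Reactants: 3 2,3-dibromo-4,5-dimethoxybenzaldehyde
Product: 4 2,3-dibromo-4,5-dimethoxybenzoic acid
Conditions: NaClO2, NaH2PO4, 2-methyl-2-butene, t-BuOH/H2O, 0 °C to rt
Reagents that add atoms: sodium chlorite, [Na+].[O-]Cl=O
Why: Pinnick oxidation; chlorous acid converts the aldehyde into the acid and 2-methyl-2-butene traps the hypochlorous acid, so the electron-rich ring is not chlorinated.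

Step 4
Reactants: 4 2,3-dibromo-4,5-dimethoxybenzoic acid
Product: 5 2,3-dibromo-1-iodo-4,5-dimethoxybenzene
Conditions: I2 (3 equiv), K3PO4, MeCN, 120 °C (sealed tube); Na2S2O3 work-up
Reagents that add atoms: iodine, II
Why: Transition-metal-free ipso-iododecarboxylation (a halodecarboxylation of the Hunsdiecker family) of an ortho-substituted, alkoxy-activated benzoate: iodine is delivered to C1, which lies para to the C4 methoxy group and is sterically loaded by the C2 bromine, CO2 is lost and the C–Br bonds are not touched.

Step 5
Reactants: 5 2,3-dibromo-1-iodo-4,5-dimethoxybenzene; 6 2,4,6-trimethoxyphenylboronic acid (2 equiv); 7 carbon monoxide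
Product: 8 (2,3-dibromo-4,5-dimethoxyphenyl)(2,4,6-trimethoxyphenyl)methanone
Conditions: PdCl2(IPr)(3-chloropyridine) (3 mol %; IPr = 1,3-bis(2,6-diisopropylphenyl)imidazol-2-ylidene), Cs2CO3, CO (4 bar), chlorobenzene, 80 °C
Reagents that add atoms: none
Why: The divalent palladium precatalyst is reduced in the flask to zerovalent palladium, which inserts into the C1–I bond of 5; migratory insertion of CO gives an aroylpalladium iodide, base-assisted transmetallation with 6 follows, and reductive elimination releases the ketone, so that both bonds from the carbonyl carbon (to C1 of ring A and to C1 of ring B) form in one catalytic cycle. The closest known reaction type is the carbonylative Suzuki–Miyaura coupling of ortho-substituted aryl iodides to hindered diaryl ketones under N-heterocyclic-carbene palladium catalysis. No ring closes and no stereocentre is formed. Chemoselectivity for C–I over the two C–Br bonds is required and rests on the weaker C–I bond and on the low reactivity of CO-ligated zerovalent palladium toward aryl bromides at 80 °C. CO uptake must precede transmetallation, which the CO pressure and the slow transmetallation of the doubly ortho-methoxylated boronic acid secure, while the ortho bromine of 5 speeds acyl formation by steric relief. Protodeboronation of 6 is countered by the anhydrous carbonate base in a non-protic solvent and by the excess of 6.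

Step 6
Reactants: 8 (2,3-dibromo-4,5-dimethoxyphenyl)(2,4,6-trimethoxyphenyl)methanone
Product: 10 2-[(2,3-dibromo-4,5-dimethoxyphenyl)methyl]-1,3,5-trimethoxybenzene, via diarylmethanol 9 (not isolated)
Conditions: Et3SiH (3 equiv), CF3CO2H, CH2Cl2, 0 °C to rt
Reagents that add atoms: none
Why: Ionic hydrogenation; the protonated ketone accepts hydride from the silane to give carbinol 9, which ionises to a diarylmethyl cation strongly stabilised by the 2,4,6-trimethoxyphenyl ring and is reduced a second time, and aryl bromides are inert to silane and acid, as in reductions of halogenated benzophenones.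

Step 7
Reactants: 10 2-[(2,3-dibromo-4,5-dimethoxyphenyl)methyl]-1,3,5-trimethoxybenzene
Product: 11 2-bromo-4-[(2,3-dibromo-4,5-dimethoxyphenyl)methyl]-1,3,5-trimethoxybenzene
Conditions: NBS (1.0 equiv), MeCN, −20 to 0 °C, dark
Reagents that add atoms: N-bromosuccinimide, O=C1CCC(=O)N1Br
Why: Electrophilic aromatic bromination; the trimethoxy ring B is far more nucleophilic than the dibrominated ring A, its two free positions are equivalent, and the first bromine deactivates the ring and twists the flanking methoxy groups, so one equivalent of NBS should stop at the monobromide.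

Step 8
Reactants: 11 2-bromo-4-[(2,3-dibromo-4,5-dimethoxyphenyl)methyl]-1,3,5-trimethoxybenzene
Product: 12 vidalol A (2-bromo-4-[(2,3-dibromo-4,5-dihydroxyphenyl)methyl]benzene-1,3,5-triol)
Conditions: BBr3 (8 equiv), CH2Cl2, −78 °C to rt; then ice-water, work-up under argon
Reagents that add atoms: none
Why: Lewis-acid ether cleavage; BBr3 coordinates each methoxy oxygen, bromide removes the methyl group by SN2 and hydrolysis frees the five phenols, while aryl bromides and the diarylmethane link are retained at or below room temperature, as is usual in the end game of bromophenol syntheses.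

**Compound list**

1 | 5-bromovanillin (3-bromo-4-hydroxy-5-methoxybenzaldehyde) | COc1cc(C=O)cc(Br)c1O | starting material
2 | 2,3-dibromo-4-hydroxy-5-methoxybenzaldehyde (5,6-dibromovanillin) | COc1cc(C=O)c(Br)c(Br)c1O | intermediate
3 | 2,3-dibromo-4,5-dimethoxybenzaldehyde | COc1cc(C=O)c(Br)c(Br)c1OC | intermediate
4 | 2,3-dibromo-4,5-dimethoxybenzoic acid | COc1cc(C(=O)O)c(Br)c(Br)c1OC | intermediate
5 | 2,3-dibromo-1-iodo-4,5-dimethoxybenzene | COc1cc(I)c(Br)c(Br)c1OC | intermediate
6 | 2,4,6-trimethoxyphenylboronic acid | COc1cc(OC)c(B(O)O)c(OC)c1 | starting material
7 | carbon monoxide | [C-]#[O+] | starting material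
8 | (2,3-dibromo-4,5-dimethoxyphenyl)(2,4,6-trimethoxyphenyl)methanone | COc1cc(C(=O)c2c(OC)cc(OC)cc2OC)c(Br)c(Br)c1OC | intermediate
9 | (2,3-dibromo-4,5-dimethoxyphenyl)(2,4,6-trimethoxyphenyl)methanol (racemic, formed in the flask, not isolated) | COc1cc(C(O)c2c(OC)cc(OC)cc2OC)c(Br)c(Br)c1OC | intermediate
10 | 2-[(2,3-dibromo-4,5-dimethoxyphenyl)methyl]-1,3,5-trimethoxybenzene | COc1cc(Cc2c(OC)cc(OC)cc2OC)c(Br)c(Br)c1OC | intermediate
11 | 2-bromo-4-[(2,3-dibromo-4,5-dimethoxyphenyl)methyl]-1,3,5-trimethoxybenzene | COc1cc(Cc2c(OC)cc(OC)c(Br)c2OC)c(Br)c(Br)c1OC | intermediate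
12 | vidalol A (2-bromo-4-[(2,3-dibromo-4,5-dihydroxyphenyl)methyl]benzene-1,3,5-triol) | Oc1cc(Cc2c(O)cc(O)c(Br)c2O)c(Br)c(Br)c1O | target

**Step count**

Total: 8 steps. Longest linear sequence: 8 steps (1 to 12); compounds 6 and 7 are purchased.

**Steps most likely to fail**

Step 5 (key step). Protodeboronation of the electron-rich, doubly ortho-substituted boronic acid may outrun transmetallation. Direct biaryl coupling without CO uptake or insertion of palladium into a C–Br bond may also compete. The fallback sets out from acid 4 and returns to the route at ketone 8, so steps 4 and 5 are bypassed. Acid 4 would be treated with oxalyl chloride and catalytic DMF in CH2Cl2 to give 2,3-dibromo-4,5-dimethoxybenzoyl chloride F1. Purchased 1,3,5-trimethoxybenzene (COc1cc(OC)cc(OC)c1) would then be acylated with it under AlCl3 in CH2Cl2 at 0 °C (Friedel–Crafts acylation); all three ring positions of that arene are equivalent, so only ketone 8 can form.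

Step 4. Ipso attack of iodine may be sluggish because the ring carries two bromines and the para methoxy group is twisted out of conjugation. Unchanged acid, protodecarboxylation or iodination at the free C6 position could then result. The fallback sets out from acid 4 and returns at iodide 5. A Curtius rearrangement with diphenylphosphoryl azide and Et3N in t-BuOH at reflux would pass through 2,3-dibromo-4,5-dimethoxybenzoyl azide F2 and 2,3-dibromo-1-isocyanato-4,5-dimethoxybenzene F3 to tert-butyl (2,3-dibromo-4,5-dimethoxyphenyl)carbamate F4. CF3CO2H in CH2Cl2 would free 2,3-dibromo-4,5-dimethoxyaniline F5. Diazotisation with NaNO2 and p-toluenesulfonic acid in MeCN/H2O would give 2,3-dibromo-4,5-dimethoxybenzenediazonium tosylate F6, which with KI in the same flask should give iodide 5 (Sandmeyer-type iododediazoniation).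

Step 8. The ring B bromine may be lost or may migrate by protodebromination of the highly activated phloroglucinol ring in the acid set free on quenching. Cleavage of the hindered methyl ethers may be incomplete, and the polyphenol may oxidise in air. The fallback sets out from 10 and returns at target 12, reversing the order of bromination and deprotection so that the ring B bromine never meets BBr3. Compound 10 would be demethylated with BBr3 in CH2Cl2 to 2-[(2,3-dibromo-4,5-dihydroxyphenyl)methyl]benzene-1,3,5-triol F7. One equivalent of NBS in THF at −78 °C should then brominate one of the two equivalent positions of the phloroglucinol ring, which is far more nucleophilic than the dibromocatechol ring, to give 12.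

**Further compounds**

F1 | step 5 | 2,3-dibromo-4,5-dimethoxybenzoyl chloride | COc1cc(C(=O)Cl)c(Br)c(Br)c1OC
F2 | step 4 | 2,3-dibromo-4,5-dimethoxybenzoyl azide | COc1cc(C(=O)N=[N+]=[N-])c(Br)c(Br)c1OC
F3 | step 4 | 2,3-dibromo-1-isocyanato-4,5-dimethoxybenzene | COc1cc(N=C=O)c(Br)c(Br)c1OC
F4 | step 4 | tert-butyl (2,3-dibromo-4,5-dimethoxyphenyl)carbamate | COc1cc(NC(=O)OC(C)(C)C)c(Br)c(Br)c1OC
F5 | step 4 | 2,3-dibromo-4,5-dimethoxyaniline | COc1cc(N)c(Br)c(Br)c1OC
F6 | step 4 | 2,3-dibromo-4,5-dimethoxybenzenediazonium 4-methylbenzenesulfonate | COc1cc([N+]#N)c(Br)c(Br)c1OC.Cc1ccc(S(=O)(=O)[O-])cc1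
F7 | step 8 | 2-[(2,3-dibromo-4,5-dihydroxyphenyl)methyl]benzene-1,3,5-triol | Oc1cc(Cc2c(O)cc(O)cc2O)c(Br)c(Br)c1O
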